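**Plan**

- Retrosynthesis: the two aryl O–Si bonds are cut first. The furan is then opened by adding ethanol back across C5/C2 and cutting the ring C3–C4 bond (ring-closing metathesis). The O1–C5 acetal bond, the ester C–O bond, the C4–carbinol bond and the C2–C3 bond follow in turn.
- Enabling feature: in the furan ring, O1–C2(aryl)–C3 is a 1-arylallyl alcohol and C4–C5 is a 2-substituted acrolein with C5 at the aldehyde oxidation level. C3–C4 is therefore an alkene-to-alkene junction, and the C5 alkoxy group together with the benzylic C2–H allows aromatisation.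
- Forward: the side-chain half (vinyllithium addition, oxidation, CBS reduction, acylation) and the aryl half (silylation, vinyl Grignard addition) are made separately and joined through O1–C5 as a mixed acetal. The only new ring, the furan, is closed at C3–C4 and aromatised in one flask; desilylation ends the route.
- Stereochemistry: the (R)-carbinol centre comes from reduction of an enone with the (S)-CBS catalyst, and the (R)-2-methylbutanoyl centre from the purchased acid. The acetal and benzylic centres are left uncontrolled because aromatisation removes both.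

Key step: step 9

Remark: (R)-2-methylbutanoic acid is assumed to be bought as the single enantiomer; compounds 12, 13 and 14 are carried as mixtures at the benzylic and acetal centres.

**Route**

Step 1
Reactants: 1 4-methylpent-3-en-1-ol
Product: 2 4-methylpent-3-enal
Conditions: Dess–Martin periodinane, pyridine, CH2Cl2, 0 °C to rt; short silica plug, careful concentration, used at once
Reagents that add atoms: none
Why: Dess–Martin oxidation of the primary alcohol under pyridine-buffered, non-aqueous conditions should stop at the aldehyde and leave the skipped trisubstituted alkene out of conjugation.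

Step 2
Reactants: 3 2-bromoacrolein diethyl acetal (2-bromo-3,3-diethoxyprop-1-ene); 2 4-methylpent-3-enal
Product: 5 rac-2-(diethoxymethyl)-6-methylhepta-1,5-dien-3-ol, via (3,3-diethoxyprop-1-en-2-yl)lithium 4 (not isolated)
Conditions: n-BuLi, THF, −78 °C; then 2, −78 °C; H2O quench
Reagents that add atoms: none
Why: Bromine–lithium exchange gives a vinyllithium that keeps its acetal at −78 °C and should add 1,2 to the aldehyde faster than it enolises it (organolithium carbonyl addition); the new carbinol centre is racemic and is reset in steps 3 and 4.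

Step 3
Reactants: 5 rac-2-(diethoxymethyl)-6-methylhepta-1,5-dien-3-ol
Product: 6 2-(diethoxymethyl)-6-methylhepta-1,5-dien-3-one
Conditions: Dess–Martin periodinane, pyridine, CH2Cl2, 0 °C
Reagents that add atoms: none
Why: Dess–Martin oxidation of the secondary allylic alcohol is neutral enough to spare the acetal and to leave the doubly activated methylene of the skipped dienone unenolised.

Step 4
Reactants: 6 2-(diethoxymethyl)-6-methylhepta-1,5-dien-3-one
Product: 7 (3R)-2-(diethoxymethyl)-6-methylhepta-1,5-dien-3-ol
Conditions: (S)-Me-CBS (20 mol %), catecholborane, toluene, −78 °C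
Reagents that add atoms: none
Why: Corey–Bakshi–Shibata reduction: the ketone oxygen binds the ring boron of the (S)-oxazaborolidine anti to its larger substituent, the branched 1-(diethoxymethyl)vinyl group, and hydride passes from the nitrogen-bound borane to the face that gives the (R)-alcohol, while catecholborane at −78 °C should leave both alkenes alone.

Step 5
Reactants: 7 (3R)-2-(diethoxymethyl)-6-methylhepta-1,5-dien-3-ol; 8 (R)-2-methylbutanoic acid
Product: 9 (3R)-2-(diethoxymethyl)-6-methylhepta-1,5-dien-3-yl (2R)-2-methylbutanoate
Conditions: DCC, DMAP (cat.), CH2Cl2, 0 °C to rt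
Reagents that add atoms: none
Why: Steglich esterification through the acylpyridinium ion acylates the hindered allylic alcohol at oxygen without breaking its C–O bond, and low temperature with catalytic DMAP should keep the α-centre of the acid from epimerising.

Step 6
Reactants: 10 2,5-dihydroxybenzaldehyde
Product: 11 2,5-bis(tert-butyldimethylsilyloxy)benzaldehyde
Conditions: TBSCl, imidazole, DMF, rt
Reagents that add atoms: tert-butyldimethylsilyl chloride (TBSCl), CC(C)(C)[Si](C)(C)Cl
Why: Silylation of both phenols with a silyl chloride and imidazole is standard; the hydrogen-bonded ortho phenol reacts last but should go to completion with excess reagent.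

Step 7
Reactants: 11 2,5-bis(tert-butyldimethylsilyloxy)benzaldehyde
Product: 12 rac-1-[2,5-bis(tert-butyldimethylsilyloxy)phenyl]prop-2-en-1-ol
Conditions: CH2=CHMgBr, THF, −78 °C; AcOH quench at −78 °C
Reagents that add atoms: vinylmagnesium bromide, C=C[Mg]Br
Why: Grignard addition to the aryl aldehyde gives the racemic allylic alcohol, and protonation at −78 °C should forestall migration of the ortho silyl group to the magnesium alkoxide; the benzylic centre needs no control because it is erased in step 9.

Step 8
Reactants: 9 (3R)-2-(diethoxymethyl)-6-methylhepta-1,5-dien-3-yl (2R)-2-methylbutanoate; 12 rac-1-[2,5-bis(tert-butyldimethylsilyloxy)phenyl]prop-2-en-1-ol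
Product: 13 (3R)-2-{ethoxy[1-(2,5-bis(tert-butyldimethylsilyloxy)phenyl)allyloxy]methyl}-6-methylhepta-1,5-dien-3-yl (2R)-2-methylbutanoate (mixture at the acetal and benzylic centres)
Conditions: 12 (2 equiv), PPTS (10 mol %), 5 Å MS, toluene, 50 °C, reduced pressure
Reagents that add atoms: none
Why: Acid-catalysed transacetalisation: loss of ethanol from 9 gives a 2-substituted alkoxyallyl oxocarbenium ion that alcohol 12 captures at the acetal carbon, removal of ethanol drives the exchange, and a second exchange is held back by the bulk of both partners; all diastereomers formed lead to the same furan.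

Step 9
Reactants: 13 (3R)-2-{ethoxy[1-(2,5-bis(tert-butyldimethylsilyloxy)phenyl)allyloxy]methyl}-6-methylhepta-1,5-dien-3-yl (2R)-2-methylbutanoate
Product: 15 (1R)-1-{5-[2,5-bis(tert-butyldimethylsilyloxy)phenyl]furan-3-yl}-4-methylpent-3-en-1-yl (2R)-2-methylbutanoate, via 2-ethoxy-2,5-dihydrofuran ester 14 (not isolated)
Conditions: Hoveyda–Grubbs II (10 mol %), 1,4-benzoquinone (10 mol %), toluene, 80 °C, argon sparge; then PPTS (20 mol %), 40 °C
Reagents that add atoms: none
Why: The ruthenium alkylidene loads on the monosubstituted vinyl group of 13, adds across the tethered geminal alkene to a ruthenacyclobutane and cycloreverts with loss of ethylene, so the C3–C4 bond and the five-membered ring of 14 arise in one ring-closing metathesis event. The closest known reaction type is the ring-closing metathesis of allyl mixed acetals of acrolein and 2-substituted acroleins to 2-alkoxy-2,5-dihydrofurans, followed by acid-promoted loss of alcohol to the furan. Pyridinium tosylate then ionises the cyclic acetal to an oxocarbenium ion conjugated with the ring alkene, and loss of the benzylic C2 proton gives the aromatic furan. No stereocentre is formed: the benzylic and acetal centres of 13 are both erased, so all four diastereomers should converge on 15, while the carbinol and 2-methylbutanoyl centres are not touched by a neutral catalyst and a weak acid. The step needs chemoselectivity among three alkenes and 2,4-regiochemistry: the vinyl group is the only fast initiation site, closure onto the geminal alkene gives a five-membered ring whereas the trisubstituted prenyl alkene could only give an eight-membered one, and the substitution pattern is fixed by the connectivity of the acetal. Benzoquinone is added to suppress ruthenium hydride isomerisation of the allyl ether during the slow closure onto the hindered alkene.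

Step 10
Reactants: 15 (1R)-1-{5-[2,5-bis(tert-butyldimethylsilyloxy)phenyl]furan-3-yl}-4-methylpent-3-en-1-yl (2R)-2-methylbutanoate
Product: 16 (1R)-1-[5-(2,5-dihydroxyphenyl)furan-3-yl]-4-methylpent-3-en-1-yl (2R)-2-methylbutanoate
Conditions: TBAF, AcOH (1:1), THF, 0 °C, argon
Reagents that add atoms: none
Why: Fluoride-induced desilylation: aryl silyl ethers are cleaved fast because phenoxide leaves readily from the fluorosilicate, and acetic acid buffering with exclusion of air should protect the ester, its α-centre and the hydroquinone.

**Compound list**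

1 | 4-methylpent-3-en-1-ol | CC(C)=CCCO | starting material
2 | 4-methylpent-3-enal | CC(C)=CCC=O | intermediate
3 | 2-bromoacrolein diethyl acetal | C=C(Br)C(OCC)OCC | starting material
4 | (3,3-diethoxyprop-1-en-2-yl)lithium | [Li]C(=C)C(OCC)OCC | intermediate
5 | rac-2-(diethoxymethyl)-6-methylhepta-1,5-dien-3-ol | CCOC(OCC)C(=C)C(O)CC=C(C)C | intermediate
6 | 2-(diethoxymethyl)-6-methylhepta-1,5-dien-3-one | CCOC(OCC)C(=C)C(=O)CC=C(C)C | intermediate
7 | (3R)-2-(diethoxymethyl)-6-methylhepta-1,5-dien-3-ol | O[C@H](CC=C(C)C)C(=C)C(OCC)OCC | intermediate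
8 | (R)-2-methylbutanoic acid | CC[C@@H](C)C(=O)O | starting material
9 | (3R)-2-(diethoxymethyl)-6-methylhepta-1,5-dien-3-yl (2R)-2-methylbutanoate | CC[C@@H](C)C(=O)O[C@H](CC=C(C)C)C(=C)C(OCC)OCC | intermediate
10 | 2,5-dihydroxybenzaldehyde | O=Cc1cc(O)ccc1O | starting material
11 | 2,5-bis(tert-butyldimethylsilyloxy)benzaldehyde | O=Cc1cc(O[Si](C)(C)C(C)(C)C)ccc1O[Si](C)(C)C(C)(C)C | intermediate
12 | rac-1-[2,5-bis(tert-butyldimethylsilyloxy)phenyl]prop-2-en-1-ol | C=CC(O)c1cc(O[Si](C)(C)C(C)(C)C)ccc1O[Si](C)(C)C(C)(C)C | intermediate
13 | (3R)-2-{ethoxy[1-(2,5-bis(tert-butyldimethylsilyloxy)phenyl)allyloxy]methyl}-6-methylhepta-1,5-dien-3-yl (2R)-2-methylbutanoate, acetal and benzylic centres as a mixture | CC[C@@H](C)C(=O)O[C@H](CC=C(C)C)C(=C)C(OCC)OC(C=C)c1cc(O[Si](C)(C)C(C)(C)C)ccc1O[Si](C)(C)C(C)(C)C | intermediate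
14 | (1R)-1-{5-[2,5-bis(tert-butyldimethylsilyloxy)phenyl]-2-ethoxy-2,5-dihydrofuran-3-yl}-4-methylpent-3-en-1-yl (2R)-2-methylbutanoate, ring centres as a mixture | CC[C@@H](C)C(=O)O[C@H](CC=C(C)C)C1=CC(c2cc(O[Si](C)(C)C(C)(C)C)ccc2O[Si](C)(C)C(C)(C)C)OC1OCC | intermediate
15 | (1R)-1-{5-[2,5-bis(tert-butyldimethylsilyloxy)phenyl]furan-3-yl}-4-methylpent-3-en-1-yl (2R)-2-methylbutanoate | CC[C@@H](C)C(=O)O[C@H](CC=C(C)C)c1coc(-c2cc(O[Si](C)(C)C(C)(C)C)ccc2O[Si](C)(C)C(C)(C)C)c1 | intermediate
16 | (1R)-1-[5-(2,5-dihydroxyphenyl)furan-3-yl]-4-methylpent-3-en-1-yl (2R)-2-methylbutanoate | CC[C@@H](C)C(=O)O[C@H](CC=C(C)C)c1coc(-c2cc(O)ccc2O)c1 | target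

**Count and risks**

Total step count: 10. Longest linear sequence: 8 steps (steps 1–5, then 8–10).

Steps most likely to fail:

1. Step 8 (mixed acetal formation). The exchange may stall at partial conversion or spread over unchanged, singly and doubly exchanged acetals, because both partners are hindered and neither can be used in large excess. The acid may also ionise the electron-rich benzylic allylic alcohol.
   Fallback, setting out from 3 and 12 and coming back at 13: the exchange is moved to the start of the sequence, where the small commercial acetal 3 can be used in large excess. PPTS in toluene under reduced pressure should give 2-[1-(2-bromo-1-ethoxyallyloxy)allyl]-1,4-bis(tert-butyldimethylsilyloxy)benzene F1. A Nozaki–Hiyama–Kishi coupling of this vinyl bromide with aldehyde 2 (CrCl2, cat. NiCl2, DMF, rt) avoids any strongly basic organometallic next to the benzylic allylic ether and should give 2-{ethoxy[1-(2,5-bis(tert-butyldimethylsilyloxy)phenyl)allyloxy]methyl}-6-methylhepta-1,5-dien-3-ol F2 as a diastereomer mixture. Dess–Martin oxidation then gives 2-{ethoxy[1-(2,5-bis(tert-butyldimethylsilyloxy)phenyl)allyloxy]methyl}-6-methylhepta-1,5-dien-3-one F3. Reduction with the (S)-CBS catalyst and catecholborane gives (3R)-2-{ethoxy[1-(2,5-bis(tert-butyldimethylsilyloxy)phenyl)allyloxy]methyl}-6-methylhepta-1,5-dien-3-ol F4, and Steglich acylation with acid 8 returns to 13.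

2. Step 9 (ring-closing metathesis and aromatisation). After loading on the vinyl group, closure onto a geminal alkene flanked by two branched sp3 carbons may be slower than intermolecular metathesis at the vinyl group and than double-bond migration of the allyl ether, so that dimers and enol ethers build up in place of the dihydrofuran.
   Fallback, setting out from 6 and 12 and coming back at 15: the ring is closed at the ketone oxidation level. PPTS-catalysed exchange of dienone 6 with alcohol 12 gives the dienone mixed acetal F3 already described under the fallback for step 8. Its geminal alkene has a planar carbonyl carbon on one side and belongs to the enone class, for which ring-closing metathesis with second-generation catalysts is routine. Metathesis should give 1-{5-[2,5-bis(tert-butyldimethylsilyloxy)phenyl]-2-ethoxy-2,5-dihydrofuran-3-yl}-4-methylpent-3-en-1-one F5, and PPTS in the same flask 1-{5-[2,5-bis(tert-butyldimethylsilyloxy)phenyl]furan-3-yl}-4-methylpent-3-en-1-one F6. CBS reduction of this heteroaryl ketone with the (S)-catalyst (furyl large, methylene small) should give (1R)-1-{5-[2,5-bis(tert-butyldimethylsilyloxy)phenyl]furan-3-yl}-4-methylpent-3-en-1-ol F7, and Steglich acylation with acid 8 returns to 15.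

3. Step 4 (CBS reduction). Face discrimination may be incomplete because the catalyst must tell a branched alkenyl group from a sizeable prenyl-methylene group. The skipped dienone 6 may also drift into conjugation before it is reduced.

**Further compounds**

F1 | step 8 | 2-[1-(2-bromo-1-ethoxyallyloxy)allyl]-1,4-bis(tert-butyldimethylsilyloxy)benzene | C=C(Br)C(OCC)OC(C=C)c1cc(O[Si](C)(C)C(C)(C)C)ccc1O[Si](C)(C)C(C)(C)C
F2 | step 8 | 2-{ethoxy[1-(2,5-bis(tert-butyldimethylsilyloxy)phenyl)allyloxy]methyl}-6-methylhepta-1,5-dien-3-ol | CC(C)=CCC(O)C(=C)C(OCC)OC(C=C)c1cc(O[Si](C)(C)C(C)(C)C)ccc1O[Si](C)(C)C(C)(C)C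
F3 | step 8 | 2-{ethoxy[1-(2,5-bis(tert-butyldimethylsilyloxy)phenyl)allyloxy]methyl}-6-methylhepta-1,5-dien-3-one | CC(C)=CCC(=O)C(=C)C(OCC)OC(C=C)c1cc(O[Si](C)(C)C(C)(C)C)ccc1O[Si](C)(C)C(C)(C)C
F4 | step 8 | (3R)-2-{ethoxy[1-(2,5-bis(tert-butyldimethylsilyloxy)phenyl)allyloxy]methyl}-6-methylhepta-1,5-dien-3-ol | CC(C)=CC[C@@H](O)C(=C)C(OCC)OC(C=C)c1cc(O[Si](C)(C)C(C)(C)C)ccc1O[Si](C)(C)C(C)(C)C
F5 | step 9 | 1-{5-[2,5-bis(tert-butyldimethylsilyloxy)phenyl]-2-ethoxy-2,5-dihydrofuran-3-yl}-4-methylpent-3-en-1-one | CC(C)=CCC(=O)C1=CC(c2cc(O[Si](C)(C)C(C)(C)C)ccc2O[Si](C)(C)C(C)(C)C)OC1OCC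
F6 | step 9 | 1-{5-[2,5-bis(tert-butyldimethylsilyloxy)phenyl]furan-3-yl}-4-methylpent-3-en-1-one | CC(C)=CCC(=O)c1coc(-c2cc(O[Si](C)(C)C(C)(C)C)ccc2O[Si](C)(C)C(C)(C)C)c1
F7 | step 9 | (1R)-1-{5-[2,5-bis(tert-butyldimethylsilyloxy)phenyl]furan-3-yl}-4-methylpent-3-en-1-ol | CC(C)=CC[C@@H](O)c1coc(-c2cc(O[Si](C)(C)C(C)(C)C)ccc2O[Si](C)(C)C(C)(C)C)c1
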